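(The numbers in the tables are simulated for substances that don't exist, and the scatter is random.)

At the first reading, 1.25 d, Saturday's run holds 31 % of target and adds only 8 percentage points in the remaining 6.75 d, so its fast stretch is over by then, and the question is what that stretch used up.

the same everywhere: electrophile 0.050 M
- Saturday's: free base 0.030 M; protonated nucleophile 0.040 M; protic impurity 0.015 M; run made earlier
- Friday's: free base 0.057 M; protonated nucleophile 0.040 M; protic impurity 0.015 M; run made earlier
- Monday's: free base 0.098 M; protonated nucleophile 0.040 M; protic impurity 0.015 M; run made earlier
- south-east: free base 0.0400 M; protonated nucleophile 0.0400 M; protic impurity 0.0150 M; time 10 d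
- south-west: free base 0.0600 M; protonated nucleophile 0.0400 M; protic impurity 0.0150 M; time 10 d
- north: free base 0.0900 M; protonated nucleophile 0.0400 M; protic impurity 0.0150 M; time 10 d

- Saturday's (time / d: electrophile / %, target / %): 1.25: 68, 31; 3.00: 65, 32; 4.00: 62, 35; 6.00: 53, 36; 8.00: 50, 39
- Friday's (time / d: electrophile / %, target / %): 1.25: 48, 50; 3.00: 42, 53; 4.00: 43, 54; 6.00: 40, 57; 8.00: 37, 58
- Monday's (time / d: electrophile / %, target / %): 1.25: 35, 63; 3.00: 27, 72; 4.00: 23, 72; 6.00: 24, 79; 8.00: 20, 77

(each reading ± 1.5 percentage points)



* part of the electrophile that has reacted at the end, south-east
* part of the electrophile that has reacted at the end, south-west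
* part of the electrophile that has reacted at the end, north
* what raising the concentration of free base from its lowest to its highest value here does to the part of the electrophile that has reacted (changes below 5 percentage points count as none) (no change / it rises / it falls)

The suspect is the free base, as limiting reagent, which is paid twice if the nucleophile must first be freed from its protonated form and the acid set free with each target must then be bound. So Saturday's first reading gives the base cost, the free base charged per target formed in the fast stretch, c(free base) over target share times c(electrophile), 1.94, a reading that carries the scatter of 1.5 points. Friday's run then gets an allowance of 58.9 % from this cost and reads 50 % at 1.25 d and 58 % at 8.00 d, so the cost read at Saturday's first reading does not match Friday's reading at that same time. But Monday's allowance of 101 % meets the charge of protonated nucleophile, 80.0 % of the electrophile, and its target reads 77 %. Reckoned so, target in south-east reaches about 41.3 %, in south-west 62.0 %, and in north 80.0 %. The part reacted runs higher than target, by 11 points at Saturday's last reading and 3 points at Monday's, but it should still rise with base.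

The forecast gives 59 %, 66 % and 79 % for the part reacted, which is a different quantity from the target reckoned above, and says it rises, holding that “The acid released then appears to stall the reaction”.

South-east gives 58.9 %, south-west 66.5 % and north 77.4 %; from lowest to highest base, it rises, by 19 points.

    electrophile + nucleophile → acid set free + target (k = 2.30 M⁻¹ h⁻¹)
    nucleophile + acid set free ⇌ protonated nucleophile, settled at all times (K = 34000 M⁻¹)
    acid set free + free base ⇌ salt of the base, settled at all times (K = 3.40 × 10⁵ M⁻¹)
    electrophile + acid set free → side product (k = 0.650 M⁻¹ h⁻¹)
    protic impurity + free base → quenched reagent (k = 1.30 M⁻¹ h⁻¹)

At the end of north, the electrophile's half-life by the step to target is 89 d, long against 10 d, and the nucleophile's by that step is 1.1 d. Earlier in north, at 0.349 d, the nucleophile's half-life of 0.41 d is shorter than the 0.77 d of the protic impurity against free base, yet that impurity's step has made 0.0126 M of quenched reagent by the end. With that amount taken off the charge, the base cost allows 80.0 % of target in north, which holds 77.0 %. A neighbour of north, the same flask but with 0.085 M of electrophile, is allowed 48.4 % of target and holds 47.0 %.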